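I start by deciding whether the crystal step of target can run at all, and for that I turn the constants into times.

solid substrate 0.30 M; coupling partner 1.10 equiv; time 2.0 h

    solid substrate ⇌ dissolved substrate, rate k1*(cs1 - [dissolved substrate]) while solid is left; crystals form when [dissolved substrate] > cs1 (cs1 = 0.16 M, k1 = 2.01 × 10⁻⁴ s⁻¹)
    solid product ⇌ target, rate k2*(cs2 - [target]) while solid is left; crystals form when [target] > cs2 (cs2 = 46 mM, k2 = 0.00330 s⁻¹)
    dissolved substrate + target → side product (k3 = 0.0100 M⁻¹ s⁻¹)
    dissolved substrate + coupling partner ⇌ target (K4 = 2.92 M⁻¹, k4 = 0.00105 M⁻¹ s⁻¹)

- percent here means solid substrate units held: one side product counts as two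
- what is said of target includes solid product
- solid substrate, solid product is a solid; its amount is given per volume of the solution
- at the start none of the solid substrate is in solution
- run time (flask): 2.0 h

* amount of target and solid product together at 2.0 h, in percent of the solid substrate charged
* the change that raises the amount of target and solid product together at 2.0 h, in percent of the solid substrate charged most ("none" if none brings more than 2 percentage points) (Tuesday's / Thursday's / Sunday's / Friday's / none)
* amount of target and solid product together at 2.0 h, in percent of the solid substrate charged, after Thursday's

- Tuesday's: doubling the solubility in step 2, all else as stated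
- Thursday's: doubling the dissolution coefficient of step 2, all else as stated
- Sunday's: doubling the solubility in step 1, all else as stated
- Friday's: doubling the amount of coupling partner, all else as stated

At the bottom of my ladder stands crystal exchange of target, with a half-time of 3.50 min, but it acts once c(target) passes 46 mM. Next come the way back of coupling, 0.535 h, forward coupling at the charge, 0.56 h, and dissolution of solid substrate, 0.958 h. The run of 2.0 h is longer than each, so target has time to reach a level. Dissolution can deliver at most 77.2% of the charge by the end, even into a solution kept empty, less than the whole, so solid substrate lasts through the run.

Coupling makes target in proportion to c(dissolved substrate), and the side reaction destroys it in proportion to the same concentration. This gives a ceiling on target, the concentration at which the side reaction matches coupling even with no way back: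

ceiling = 0.00105 M⁻¹ s⁻¹ × 330 mM / 0.0100 M⁻¹ s⁻¹ = 34.6 mM

This lies below 46 mM, so crystals do not form in this flask, and I set Thursday's and Tuesday's at no gain.

The way back lowers the level (the quasi-steady state):

c(target) = ceiling × c(dissolved substrate) / (c(dissolved substrate) + 36.0 mM)

Supply balances a drain of 2 × side rate near c(dissolved substrate) = 53.3 mM, with 77.2 mM h⁻¹ in and 79.3 mM h⁻¹ out. That gives 20.7 mM, or 6.90%, reckoned with the partner held at its charge.

Friday's doubles the ceiling and balances near c(dissolved substrate) = 36.0 mM, where the level is half the new ceiling, a gain of 4.7 percentage points. For Sunday's, even a doubled c(dissolved substrate) gains 1.7 points, less than 2 points. I choose Friday's.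

The forecast gives 5.8%, Friday's and 5.8%, holding that “no solid product ever forms”.

The simulation gives 5.83%, Friday's with 4.6 points, Sunday's at −0.25 points, and 5.83% after Thursday's.

In this flask, solid substrate kept dissolving, with 44.0% still solid at 2.00 h, while target stood at 5.35% at 1.00 h and at 5.83% at 2.00 h. Over that second stretch, side product went from 8.46% to 31.2%. The ceiling, scaled by the partner left and put through the level with the dissolved substrate read at the end, gives 5.70% against the 5.83% present. The neighbour charged with 2.80 equiv reckons the same way to 12.5%, and that neighbour holds 12.5%.

Its constants were set for the occasion; the run is a simulation.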